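**Assumption:** the target has no stereocentre and no stereogenic double bond (the prenyl alkene carries two identical methyl groups), so "single enantiomer" is taken to mean the one achiral compound drawn.

**Retrosynthetic overview**
- The target is cut at its two late C–O bonds: the aryl–O–prenyl ether bond and the pyranone O1–C2 bond. The C2 methine and the prenyl group both come from one reagent, DMF diprenyl acetal, acting on 2,4-dihydroxyphenyl 3,4-dimethoxybenzyl ketone.
- The ketone is cut at the aryl–C(=O) bond into resorcinol and 3,4-dimethoxyphenylacetonitrile (Houben–Hoesch).
- DMF diprenyl acetal is cut into DMF dimethyl acetal and prenol (acetal exchange).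
- Ring order: rings A and B are bought; ring C (the pyran-4-one) is the only ring made, in the last step, in the same flask as the prenyl ether.

**Route**

Step 1
Reactants: 1 resorcinol; 2 3,4-dimethoxyphenylacetonitrile
Product: 4 1-(2,4-dihydroxyphenyl)-2-(3,4-dimethoxyphenyl)ethanone, via ketiminium chloride 3 (not isolated)
Conditions: HCl (g), ZnCl2 (0.3 equiv), Et2O, 0 °C to rt; then H2O, 100 °C
Reagents that add atoms: water, O
Why: Houben–Hoesch acylation: the HCl/ZnCl2-activated nitrile attacks resorcinol at C4 (ortho to one OH, para to the other), the ketiminium salt 3 separates and is deactivated towards a second acylation, and hot water hydrolyses it to the ketone; no stereocentre is formed.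

Step 2
Reactants: 5 N,N-dimethylformamide dimethyl acetal; 6 3-methylbut-2-en-1-ol (prenol)
Product: 7 N,N-dimethylformamide bis(3-methylbut-2-en-1-yl) acetal
Conditions: 6 (3 equiv), cyclohexane, 80 °C, MeOH removed as azeotrope; then 40 °C/1 mbar (strip excess 6); used when 1H NMR shows <2% OMe
Reagents that add atoms: none
Why: Transacetalisation (alcohol exchange) of an amide acetal through the alkoxymethyleneiminium ion, pulled to the bis-prenyl acetal by removing methanol; the pot stays below 90 °C so the allylic amide acetal does not enter the thermal carbene [2,3]-rearrangement; no stereocentre is formed.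

Step 3
Reactants: 4 1-(2,4-dihydroxyphenyl)-2-(3,4-dimethoxyphenyl)ethanone; 7 N,N-dimethylformamide bis(3-methylbut-2-en-1-yl) acetal
Product: 10 7-prenyloxy-3',4'-dimethoxyisoflavone, via enaminone 8 (not isolated), via 7-hydroxyisoflavone 9 (not isolated)
Conditions: 7 (3.0 equiv), dry PhMe, 60 °C, N2 sweep, 3 h; then 100 °C, 6 h
Reagents that add atoms: none
Why: Proposed new method: a DMF bis-allylic acetal used as one bifunctional reagent for tandem C1-annulation/O-prenylation. Acetal 7 ionises to the prenyloxymethyleneiminium/prenoxide ion pair, which (i) condenses at the acidic ArCO–CH2–Ar methylene to enaminone 8, whose 2-OH adds to the β-carbon and expels HNMe2 (swept out by N2) to close the pyranone through the O1–C2 bond (giving 9), and (ii) is protonated by the acidic 7-OH, so the resulting phenoxide attacks the primary allylic CH2 of [Me2N=CH–O–prenyl]+ in an SN2 step with DMF as neutral leaving group (the 7-O–prenyl bond). The chelated 2-OH is the poorer nucleophile, and prenylation of the 4-OH before ring closure leads to the same product. No stereocentre is formed. The closest known reaction types are the DMF dimethyl acetal enaminone cyclisation of 2-hydroxydeoxybenzoins to isoflavones and the O-alkylation of phenols and carboxylic acids by DMF dialkyl acetals (methyl, benzyl, tert-butyl); an allylic amide acetal has not been used to deliver both the ring carbon and an O-prenyl group in one operation.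

**Compound list** (all compounds are achiral)

1 | resorcinol (benzene-1,3-diol) | Oc1cccc(O)c1 | starting material
2 | 3,4-dimethoxyphenylacetonitrile | COc1ccc(CC#N)cc1OC | starting material
3 | 1-(2,4-dihydroxyphenyl)-2-(3,4-dimethoxyphenyl)ethan-1-iminium chloride (ketiminium chloride, not isolated) | COc1ccc(CC(=[NH2+])c2ccc(O)cc2O)cc1OC.[Cl-] | intermediate
4 | 1-(2,4-dihydroxyphenyl)-2-(3,4-dimethoxyphenyl)ethanone | COc1ccc(CC(=O)c2ccc(O)cc2O)cc1OC | intermediate
5 | N,N-dimethylformamide dimethyl acetal (1,1-dimethoxy-N,N-dimethylmethanamine) | COC(OC)N(C)C | starting material
6 | 3-methylbut-2-en-1-ol (prenol) | CC(C)=CCO | starting material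
7 | N,N-dimethylformamide bis(3-methylbut-2-en-1-yl) acetal (1,1-bis(3-methylbut-2-enyloxy)-N,N-dimethylmethanamine) | CN(C)C(OCC=C(C)C)OCC=C(C)C | intermediate
8 | 3-(dimethylamino)-1-(2,4-dihydroxyphenyl)-2-(3,4-dimethoxyphenyl)prop-2-en-1-one (enaminone; push–pull C=C of labile geometry, not isolated) | CN(C)C=C(C(=O)c1ccc(O)cc1O)c1ccc(OC)c(OC)c1 | intermediate
9 | 7-hydroxy-3',4'-dimethoxyisoflavone (7-hydroxy-3-(3,4-dimethoxyphenyl)chromen-4-one, not isolated) | COc1ccc(-c2coc3cc(O)ccc3c2=O)cc1OC | intermediate
10 | 7-prenyloxy-3',4'-dimethoxyisoflavone (3-(3,4-dimethoxyphenyl)-7-(3-methylbut-2-enyloxy)chromen-4-one) | COc1ccc(-c2coc3cc(OCC=C(C)C)ccc3c2=O)cc1OC | target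

**Step count:** 3 steps in total. Longest linear sequence: 2 steps (step 1 then step 3; step 2 makes the reagent for the convergent last step).

**Three steps most likely to fail, with fallbacks**

1. Step 3 (proposed new step). Risks: prenyl transfer stalls at 9; some attack at the tertiary allyl terminus or C-prenylation at C8; 2-O-prenylation before ring closure; thermal rearrangement of 7 if overheated. Fallback, known chemistry only: it sets out from 4 and comes back to the route at 10. Compound 4 is condensed with DMF dimethyl acetal 5 (THF, 65 °C), the established enaminone cyclisation through 8, and 7-hydroxy-3',4'-dimethoxyisoflavone 9 is isolated by filtration. Compound 9 is then O-alkylated with prenyl bromide (BrCC=C(C)C) and K2CO3 in refluxing acetone (Williamson ether synthesis) to give 10. Crude material from a stalled step 3, which is mainly 9, can be fed directly into this alkylation. New compounds: none F0.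

2. Step 2. Risks: incomplete exchange leaves a methyl prenyl mixed acetal, which would give the 7-methoxy isoflavone in step 3; heating may trigger rearrangement of the allylic acetal. Fallback: it sets out from 6 and comes back to the route at 7. Prenol 6 (2 equiv) is used to alcoholyse tris(dimethylamino)methane (CN(C)C(N(C)C)N(C)C) at 20–40 °C under an N2 sweep. The first exchange gives bis(dimethylamino)(3-methylbut-2-enyloxy)methane F1, and a second exchange with 6 gives 7. This changes the approach: an orthoamide is the C1 source, gaseous dimethylamine is the driving force, no heating is needed and no methoxy group is present anywhere.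

3. Step 1. Risks: dry HCl handling, oiling of the ketiminium salt, moderate yield. Fallback: it sets out from 1 and comes back to the route at 4. Resorcinol 1 is C-acylated directly with 3,4-dimethoxyphenylacetic acid (COc1ccc(CC(=O)O)cc1OC) in BF3·OEt2 as Lewis-acidic solvent at 85 °C, followed by aqueous NaOAc work-up (Friedel–Crafts acylation). The electrophile is a carboxylic acid instead of a nitrile, with no ketiminium intermediate and no HCl gas. New compounds: none F0.

**Further compounds**

F0 | step 1 | none | none
F1 | step 2 | bis(dimethylamino)(3-methylbut-2-enyloxy)methane | CN(C)C(OCC=C(C)C)N(C)C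
F0 | step 3 | none | none
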